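The cyclohexene ring (C1 = CH–OAc, C2 = CH2, C3 = CH=, C4 = C(Me)=, C5 = CH–CH2OAr, C6 = CMe2) is cut into two three-carbon halves, C1–C2–C3 and C4–C5–C6. One operation joins them: a 3-silyloxyallylidene phosphorane adds through its oxygen-bearing terminus to the isopropylidene carbon of ethyl 2-acetyl-3-methylbut-2-enoate (C1–C6 bond), then olefinates the acetyl group intramolecularly (C3=C4 bond). The step exploits that C6 is a gem-dimethyl carbon next to an ester-derived carbon, and that C4 is a methyl-bearing vinylic carbon, i.e. a masked acetyl group. C1 emerges as a silyl enol ether; a hydroxyl-directed reduction then sets the trans relationship and a lipase the absolute configuration.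

Key step: step 3

Remark: compounds 9–12 and 14 are racemates; their SMILES show the enantiomer that is carried into 15. The enol ether geometry of 5–8 is immaterial and is left unspecified.

Step 1
Reactants: 1 ethyl acetoacetate; 2 acetone
Product: 3 ethyl 2-acetyl-3-methylbut-2-enoate
Conditions: TiCl4, pyridine, THF, 0 °C to rt
Reagents that add atoms: none
Why: Knoevenagel condensation promoted by TiCl4/pyridine, the usual way to condense a simple ketone with a β-keto ester; the alkene carries two identical methyl groups, so no stereochemical issue arises.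

Step 2
Reactants: 4 acrolein
Product: 5 [3-(tert-butyldimethylsilyloxy)prop-2-en-1-yl]triphenylphosphonium trifluoromethanesulfonate
Conditions: PPh3, TBSOTf, THF, −78 °C to rt
Reagents that add atoms: triphenylphosphine c1ccc(cc1)P(c1ccccc1)c1ccccc1; tert-butyldimethylsilyl trifluoromethanesulfonate CC(C)(C)[Si](C)(C)OS(=O)(=O)C(F)(F)F
Why: phosphoniosilylation of an enal, in which PPh3 adds in conjugate fashion to the silyl-triflate-activated acrolein and the enolate is trapped on oxygen; no stereocentre is formed.

Step 3
Reactants: 5 [3-(tert-butyldimethylsilyloxy)prop-2-en-1-yl]triphenylphosphonium trifluoromethanesulfonate; 3 ethyl 2-acetyl-3-methylbut-2-enoate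
Product: 9 rac-ethyl 5-(tert-butyldimethylsilyloxy)-2,6,6-trimethylcyclohexa-2,4-diene-1-carboxylate, via silyloxyallylidene phosphorane 6 (not isolated), via vinylphosphonium enolate 7 (not isolated), via keto ylide 8 (not isolated)
Conditions: NaN(SiMe3)2, THF, −78 °C; then 3, −78 °C to rt, then 60 °C
Reagents that add atoms: none
Why: [3+3] cyclohexadiene annulation of an allylidenephosphorane with an enone: the γ-carbon of 6 (the silyloxy-bearing terminus) adds in Michael fashion to the isopropylidene carbon of 3 and forms the C1–C6 bond (7), proton transfer from that γ-CH to the β-keto ester enolate regenerates an allylic ylide (8), and its ylide carbon olefinates the acetyl carbonyl intramolecularly to form the C3=C4 double bond with loss of Ph3PO. The closest known reaction is the annulation of unsubstituted allylidenetriphenylphosphorane with alkylidene acetoacetates and other enones to cyclohexa-1,3-dienes; here the phosphorane only carries an extra γ-silyloxy group. The six-membered carbocycle is closed in the Wittig event, a 6-exo-trig attack of the ylide carbon on the ketone through an oxaphosphetane, which can only deliver the cis ring alkene. The single new stereocentre C5 arises by uncontrolled protonation of the ester enolate, so 9 is racemic and is resolved in step 8. The step needs γ- instead of α-attack of the ylide and conjugate addition instead of direct olefination of the ketone; the bulky PPh3 group on the α-carbon, the hindered cross-conjugated acetyl group and the doubly activated alkene of 3 should favour this. Oxygen at C1 is carried on as a silyl dienol ether, a protected ketone that survives the ester reduction of step 4.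

Step 4
Reactants: 9 rac-ethyl 5-(tert-butyldimethylsilyloxy)-2,6,6-trimethylcyclohexa-2,4-diene-1-carboxylate
Product: 10 rac-[5-(tert-butyldimethylsilyloxy)-2,6,6-trimethylcyclohexa-2,4-dien-1-yl]methanol
Conditions: i-Bu2AlH, CH2Cl2, −78 to 0 °C
Reagents that add atoms: none
Why: hydride reduction of the ester to the primary alcohol at low temperature; the silyl dienol ether (the masked C1 ketone) and the C5 stereocentre are untouched.

Step 5
Reactants: 10 rac-[5-(tert-butyldimethylsilyloxy)-2,6,6-trimethylcyclohexa-2,4-dien-1-yl]methanol
Product: 11 rac-5-(hydroxymethyl)-4,6,6-trimethylcyclohex-3-en-1-one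
Conditions: Bu4NF, AcOH, THF, −20 °C
Reagents that add atoms: none
Why: fluoride cleaves the O–Si bond and the buffered dienolate is protonated kinetically at its α-carbon (C2), so the C1 ketone is released with the C3=C4 alkene kept out of conjugation (deconjugative protonation of a dienolate); no new stereocentre.

Step 6
Reactants: 11 rac-5-(hydroxymethyl)-4,6,6-trimethylcyclohex-3-en-1-one
Product: 12 rac-(1R,5R)-5-(hydroxymethyl)-4,6,6-trimethylcyclohex-3-en-1-ol (trans-diol)
Conditions: Me4NBH(OAc)3, MeCN/AcOH, −30 °C
Reagents that add atoms: none
Why: hydroxyl-directed triacetoxyborohydride reduction, in which the reagent is inert to the ketone until the C5 hydroxymethyl group exchanges onto boron and the bound hydride is then delivered to the C1 carbonyl from the face of that arm, placing the new C1 hydroxyl anti to it (trans, C1 set relative to C5).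

Step 7
Reactants: 12 rac-(1R,5R)-5-(hydroxymethyl)-4,6,6-trimethylcyclohex-3-en-1-ol; 13 7-hydroxycoumarin (umbelliferone)
Product: 14 rac-7-{[(1R,5R)-5-hydroxy-2,6,6-trimethylcyclohex-2-en-1-yl]methoxy}-2H-chromen-2-one
Conditions: PPh3, DIAD, THF, 0 °C to rt
Reagents that add atoms: none
Why: Mitsunobu etherification with an acidic phenol, in which only the primary carbinol is activated and displaced, the C1 hydroxyl next to the quaternary carbon does not react, and the trans-1,4-diol cannot close to a cyclic ether; no stereocentre is touched.

Step 8
Reactants: 14 rac-7-{[(1R,5R)-5-hydroxy-2,6,6-trimethylcyclohex-2-en-1-yl]methoxy}-2H-chromen-2-one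
Product: 15 (1R,5R)-4,6,6-trimethyl-5-{[(2-oxo-2H-chromen-7-yl)oxy]methyl}cyclohex-3-en-1-yl acetate (CNP0170350.1)
Conditions: lipase PS (Burkholderia cepacia), vinyl acetate, t-BuOMe, 35 °C, stopped near half conversion
Reagents that add atoms: vinyl acetate CC(=O)OC=C
Why: lipase-catalysed kinetic resolution by irreversible acyl transfer, in which the usual preference of lipases for the secondary carbinol with the large group (quaternary C6 side) and the medium group (C2 methylene) in this arrangement should acetylate the (1R) enantiomer to the target, while the (1S,5S)-alcohol stays behind and is removed by chromatography.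

Compound list
1 | ethyl acetoacetate | CCOC(=O)CC(C)=O | starting material
2 | acetone | CC(C)=O | starting material
3 | ethyl 2-acetyl-3-methylbut-2-enoate | CCOC(=O)C(C(C)=O)=C(C)C | intermediate
4 | acrolein | C=CC=O | starting material
5 | [3-(tert-butyldimethylsilyloxy)prop-2-en-1-yl]triphenylphosphonium trifluoromethanesulfonate | CC(C)(C)[Si](C)(C)OC=CC[P+](c1ccccc1)(c1ccccc1)c1ccccc1.[O-]S(=O)(=O)C(F)(F)F | intermediate
6 | [3-(tert-butyldimethylsilyloxy)prop-2-en-1-ylidene]triphenylphosphorane (not isolated) | CC(C)(C)[Si](C)(C)OC=CC=P(c1ccccc1)(c1ccccc1)c1ccccc1 | intermediate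
7 | conjugate adduct, vinylphosphonium β-keto ester enolate zwitterion (not isolated) | CCOC(=O)C(=C(C)[O-])C(C)(C)C(O[Si](C)(C)C(C)(C)C)C=C[P+](c1ccccc1)(c1ccccc1)c1ccccc1 | intermediate
8 | allylic ylide of the β-keto ester (not isolated) | CCOC(=O)C(C(C)=O)C(C)(C)C(O[Si](C)(C)C(C)(C)C)=CC=P(c1ccccc1)(c1ccccc1)c1ccccc1 | intermediate
9 | rac-ethyl 5-(tert-butyldimethylsilyloxy)-2,6,6-trimethylcyclohexa-2,4-diene-1-carboxylate | CC(C)(C)[Si](C)(C)OC1=CC=C(C)[C@@H](C(=O)OCC)C1(C)C | intermediate
10 | rac-[5-(tert-butyldimethylsilyloxy)-2,6,6-trimethylcyclohexa-2,4-dien-1-yl]methanol | CC(C)(C)[Si](C)(C)OC1=CC=C(C)[C@@H](CO)C1(C)C | intermediate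
11 | rac-5-(hydroxymethyl)-4,6,6-trimethylcyclohex-3-en-1-one | O=C1CC=C(C)[C@@H](CO)C1(C)C | intermediate
12 | rac-(1R,5R)-5-(hydroxymethyl)-4,6,6-trimethylcyclohex-3-en-1-ol | O[C@@H]1CC=C(C)[C@@H](CO)C1(C)C | intermediate
13 | 7-hydroxycoumarin (umbelliferone) | Oc1ccc2ccc(=O)oc2c1 | starting material
14 | rac-7-{[(1R,5R)-5-hydroxy-2,6,6-trimethylcyclohex-2-en-1-yl]methoxy}-2H-chromen-2-one | O[C@@H]1CC=C(C)[C@@H](COc2ccc3ccc(=O)oc3c2)C1(C)C | intermediate
15 | (1R,5R)-4,6,6-trimethyl-5-{[(2-oxo-2H-chromen-7-yl)oxy]methyl}cyclohex-3-en-1-yl acetate | CC(=O)O[C@@H]1CC=C(C)[C@@H](COc2ccc3ccc(=O)oc3c2)C1(C)C | target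

Total step count: 8. Longest linear sequence: 7 steps (steps 2 to 8 from acrolein; equally step 1 and steps 3 to 8 from ethyl acetoacetate).

Steps most likely to fail

Step 3. The ylide may react in the wrong mode: direct olefination of the acetyl group, or attack through the phosphorus-bearing carbon, may outrun γ-conjugate addition at the hindered isopropylidene carbon. The fallback sets out from 5 and 3 and uses the olefination mode on purpose. The ylide (n-BuLi, THF, −78 °C) is condensed with the acetyl carbonyl of 3 to give the triene ethyl (3Z)-6-(tert-butyldimethylsilyloxy)-3-methyl-2-(propan-2-ylidene)hexa-3,5-dienoate F1. Heating (toluene or xylene, 110–140 °C) should close it by disrotatory 6π-electrocyclisation to rac-ethyl 5-(tert-butyldimethylsilyloxy)-2,6,6-trimethylcyclohexa-1,3-diene-1-carboxylate F2. Deprotonation at C5 with LiN(i-Pr)2 (THF, −78 °C) gives the extended enolate that 9 shares, and kinetic protonation at the ester α-carbon (AcOH, −78 °C) moves the diene out of conjugation. The fallback comes back to the route at 9.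

Step 6. Hydride may arrive from the face opposite to the hydroxymethyl arm if unbound reagent reduces the ketone, or the keto alcohol may rest as its bridged hemiketal and be reduced to a bicyclic ether. The fallback sets out from 11 and replaces directed delivery by thermodynamic control: dissolving-metal reduction (Li, liquid NH3, t-BuOH, −78 °C) should give the more stable alcohol, with the C1 hydroxyl equatorial and the C5 arm pseudoaxial to avoid strain with the C4 methyl, which is the trans-diol. No new compound is made (F0), and the fallback comes back at 12.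

Step 8. Acyl transfer may be slow or poorly selective because the carbinol sits next to a quaternary carbon. The fallback sets out from 14 and separates the enantiomers by preparative chromatography on a chiral stationary phase (supercritical CO2/MeOH), giving 7-{[(1R,5R)-5-hydroxy-2,6,6-trimethylcyclohex-2-en-1-yl]methoxy}-2H-chromen-2-one F3. Chemical acetylation (Ac2O, DMAP, pyridine, rt) then gives 15, where it comes back to the route.

Further compounds
F1 | step 3 | ethyl (3Z)-6-(tert-butyldimethylsilyloxy)-3-methyl-2-(propan-2-ylidene)hexa-3,5-dienoate | CCOC(=O)C(=C(C)C)/C(C)=C\C=CO[Si](C)(C)C(C)(C)C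
F2 | step 3 | rac-ethyl 5-(tert-butyldimethylsilyloxy)-2,6,6-trimethylcyclohexa-1,3-diene-1-carboxylate | CCOC(=O)C1=C(C)C=CC(O[Si](C)(C)C(C)(C)C)C1(C)C
F0 | step 6 | none | none
F3 | step 8 | 7-{[(1R,5R)-5-hydroxy-2,6,6-trimethylcyclohex-2-en-1-yl]methoxy}-2H-chromen-2-one | O[C@@H]1CC=C(C)[C@@H](COc2ccc3ccc(=O)oc3c2)C1(C)C
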